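**Strategy.** Sarcodictyin A is the furanose form of a ten-membered 4-keto-7,8-diol: the C4 hemiketal carbon sits next to two hydroxyls, the tertiary O7 and the secondary O8. The route first closes C4 onto O8, as a pyranose whose macro-ring is an eight-membered oxocine (O8, C4, C3, C2, C1, C10, C9, C8). This ring is closed by metathesis on an Achmatowicz pyranone. In the last step, esterification of O8 with N-methylurocanic acid drains the pyranose through its open keto diol, so O7 takes over C4. The oxocine grows by one atom to the nine-membered oxonine, the 2,5-dihydrofuranol forms and the side chain is attached in one operation. The carbocycle comes from (R)-α-phellandrene.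

Key step: step 13

Remark (numbering): the target is numbered C1 and C10 (ring fusion), C2=C3 (C3 carries CO2Me), C4 (hemiketal), C5=C6, C7 (methyl, ring oxygen O7), C8 (ester oxygen O8), C9, C11=C12 (C11 methyl), C13, C14 (isopropyl); all intermediates keep these numbers.

Remark (chemistry): lactol 9 and pyranone 14 are used as anomer mixtures, which interconvert through their open forms; (R)-(−)-α-phellandrene is assumed to be of high enantiomeric purity.

Step 1
Reactants: 1 (R)-(−)-α-phellandrene
Product: 2 cis-fused 8,8-dichloro-2-methyl-5-(propan-2-yl)bicyclo[4.2.0]oct-2-en-7-one (four-membered ring anti to isopropyl)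
Conditions: Cl3CCOCl, Zn (activated), Et2O, ultrasound, 20 °C
Reagents that add atoms: trichloroacetyl chloride, ClC(=O)C(Cl)(Cl)Cl
Why: Thermal ketene [2+2] cycloaddition, in which dichloroketene made in the flask should add to the less substituted C1=C10 bond of the diene with its carbonyl carbon on the diene terminus C1, suprafacially (C1 and C10 cis) and on the face opposite the C14 isopropyl group, which sets C1 and C10.

Step 2
Reactants: 2 dichlorocyclobutanone
Product: 3 cis-fused 2-methyl-5-(propan-2-yl)bicyclo[4.2.0]oct-2-en-7-one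
Conditions: Zn, AcOH, 50 °C
Reagents that add atoms: none
Why: Reductive dechlorination of an α,α-dichloro ketone by zinc should leave the ring fusion and both alkenes untouched.

Step 3
Reactants: 3 cyclobutanone; 4 5-bromofuran-2-carbonyl chloride
Product: 6 methyl 2-[2-(5-bromofuran-2-yl)-2-oxoethyl]-3-methyl-6-(propan-2-yl)cyclohex-3-ene-1-carboxylate, via β-diketone 5 (not isolated)
Conditions: MgBr2·OEt2, i-Pr2NEt, CH2Cl2, 0 °C to rt; then MeOH, NaOMe (0.2 equiv), 0 °C to rt
Reagents that add atoms: methanol, CO
Why: Claisen-type C-acylation under soft enolisation at the only enolisable methylene (C9), followed by a strain-driven retro-Claisen opening in which methoxide adds to the cyclobutanone carbonyl (C2) and the C2–C9 bond breaks to the C1 ester and the furyl ketone, so the two former alkene carbons C1 and C10 keep their cis substituents.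

Step 4
Reactants: 6 keto ester
Product: 8 cis-fused δ-lactone (3S)-3-(5-bromofuran-2-yl)-5-methyl-8-(propan-2-yl)-3,4,4a,7,8,8a-hexahydro-1H-isochromen-1-one, via hydroxy ester 7 (not isolated)
Conditions: RuCl[(S,S)-TsDPEN](p-cymene) (1 mol %), HCO2H–Et3N (5:2), CH2Cl2, 25 °C; then PPTS (cat.), toluene, 40 °C
Reagents that add atoms: none
Why: Noyori asymmetric transfer hydrogenation of a heteroaryl ketone, in which the (S,S)-ligand should deliver hydride to give the (S)-carbinol at C8 under reagent control, followed by lactonisation of the δ-hydroxy ester onto the cis C1 ester.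

Step 5
Reactants: 8 lactone
Product: 9 lactol (3S)-3-(5-bromofuran-2-yl)-5-methyl-8-(propan-2-yl)-3,4,4a,7,8,8a-hexahydro-1H-isochromen-1-ol
Conditions: i-Bu2AlH (1.1 equiv), CH2Cl2, −78 °C; aqueous potassium sodium tartrate
Reagents that add atoms: none
Why: Partial reduction of a δ-lactone by an aluminium hydride should stop at the lactol because the tetrahedral aluminate is stable at −78 °C.

Step 6
Reactants: 9 lactol
Product: 10 (1S)-1-(5-bromofuran-2-yl)-2-[6-ethenyl-2-methyl-5-(propan-2-yl)cyclohex-2-en-1-yl]ethan-1-ol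
Conditions: Ph3PCH3Br, KN(SiMe3)2, THF, 0 °C; then 9, −78 to 0 °C
Reagents that add atoms: methyltriphenylphosphonium bromide, C[P+](c1ccccc1)(c1ccccc1)c1ccccc1.[Br-]
Why: Wittig methylenation of the hydroxy aldehyde in equilibrium with the lactol should give the C1 vinyl group and free O8, with low temperature protecting the C1 centre next to the transient aldehyde.

Step 7
Reactants: 11 methyl propiolate
Product: 12 methyl 2-(tributylstannyl)prop-2-enoate
Conditions: Bu3SnH, Pd(PPh3)4 (2 mol %), THF, 0 °C to rt
Reagents that add atoms: tributyltin hydride, CCCC[SnH](CCCC)CCCC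
Why: Palladium-catalysed hydrostannation of a propiolate should place tin on the α-carbon by syn addition.

Step 8
Reactants: 10 bromofuryl carbinol; 12 stannyl acrylate
Product: 13 methyl 2-{5-[(1S)-2-[6-ethenyl-2-methyl-5-(propan-2-yl)cyclohex-2-en-1-yl]-1-hydroxyethyl]furan-2-yl}prop-2-enoate
Conditions: Pd(PPh3)4 (5 mol %), CuI (10 mol %), DMF, 50 °C
Reagents that add atoms: none
Why: Stille coupling of a 2-bromofuran and an α-stannyl acrylate (copper-assisted transmetalation) should install C3 with its ester and a terminal methylene, and tolerates the free hydroxyl.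

Step 9
Reactants: 13 furyl carbinol
Product: 14 methyl 2-{(6S)-6-[[6-ethenyl-2-methyl-5-(propan-2-yl)cyclohex-2-en-1-yl]methyl]-2-hydroxy-5-oxo-5,6-dihydro-2H-pyran-2-yl}prop-2-enoate (C4 anomers)
Conditions: VO(acac)2 (5 mol %), t-BuOOH (1.1 equiv), CH2Cl2, 0 °C
Reagents that add atoms: tert-butyl hydroperoxide, CC(C)(C)OO
Why: Achmatowicz rearrangement, in which hydroxyl-directed oxidation of the furan, opening to the Z-enedione and closure of O8 onto C4 should give the pyranone hemiketal with C8 unchanged and C5=C6 fixed as Z, the remote trisubstituted alkene and the acrylate being much less reactive.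

Step 10
Reactants: 14 pyranone hemiketal
Product: 15 4,8-epoxy enone (bridged pyranone: C3 methyl ester with the ester trans to C1 across C2=C3; C4 hemiketal OH; O8–C4 bridge; C7 ketone; eight-membered oxocine O8–C4–C3–C2–C1–C10–C9–C8)
Conditions: second-generation Hoveyda–Grubbs catalyst [RuCl2(H2IMes)(=CH-C6H4-2-O-i-Pr)] (10 mol %), toluene (1 mM), 80 °C, argon sparge
Reagents that add atoms: none
Why: Ring-closing metathesis between the C1 vinyl group and the 1,1-disubstituted acrylate should close the eight-membered oxocine on the pyranose template, where only the C4 anomer with the acrylate cis to C9 can cyclise (this fixes C4) and the ring enforces the C2=C3 geometry.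

Step 11
Reactants: 15 4,8-epoxy enone
Product: 16 pyranose diol (as 15 but with C7 carrying methyl anti to C9 and hydroxyl syn to C9)
Conditions: CeCl3 (anhydrous), MeLi (3 equiv), THF, −78 °C; aqueous NH4Cl
Reagents that add atoms: methyllithium, [Li]C
Why: 1,2-Addition of a weakly basic organocerium reagent to the enone carbonyl should occur on the face opposite the C9–C1–C2–C3 bridge, which sets C7 with O7 syn to C9 as the later furanose needs, the ester and the hindered enoate being slower at −78 °C.

Step 12
Reactants: 17 1-methyl-1H-imidazole-4-carbaldehyde; 18 malonic acid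
Product: 19 (2E)-3-(1-methyl-1H-imidazol-4-yl)prop-2-enoic acid
Conditions: pyridine, piperidine (cat.), 100 °C
Reagents that add atoms: none
Why: Knoevenagel–Doebner condensation with decarboxylation should give the E acid under thermodynamic control.

Step 13
Reactants: 16 pyranose diol; 19 N-methylurocanic acid
Product: 23 sarcodictyin A, via mixed anhydride 20 (not isolated), via open keto diol 21 (not isolated), via furanose diol 22 (not isolated)
Conditions: 19, 2,4,6-trichlorobenzoyl chloride, Et3N, THF, 25 °C; then 16, DMAP, toluene, 25 to 40 °C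
Reagents that add atoms: none
Why: Under Et3N/DMAP the pyranose hemiketal 16 should equilibrate by retro-hemiketalisation with the open 4-keto-7,8-diol 21, which recloses through O7 to the furanose 22; only 21 and 22 have a free secondary hydroxyl, and its irreversible acylation by the mixed anhydride 20 (Yamaguchi esterification) pulls the equilibrium to the ring-expanded ester. The closest known reaction type is the acylative pyranose-to-furanose isomerisation of ketose hemiketals, which seen from the macro-ring is a one-atom ring expansion from oxocine to oxonine, with C7 entering the ring and O7 replacing O8 at C4. The 2,5-dihydrofuran closes by 5-exo-trig addition of O7 to the C4 carbonyl, and the same bond closes the nine-membered ring transannularly across the ten-membered carbocycle. The new C4 stereocentre is dictated by C7: with the Z C5=C6 bond O7 can reach only one face of the ketone, so the hemiketal hydroxyl ends up exo. The step needs O8 to be acylated in preference to the tertiary O7 and the hemiketal hydroxyl, which their steric shielding should secure, and it needs the Z geometry of C5=C6, fixed since step 9, to keep O7 within reach of C4.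

**Compound list**

1 | (R)-(−)-α-phellandrene, (5R)-2-methyl-5-(propan-2-yl)cyclohexa-1,3-diene | CC1=CC[C@H](C(C)C)C=C1 | starting material
2 | cis-fused 8,8-dichloro-2-methyl-5-(propan-2-yl)bicyclo[4.2.0]oct-2-en-7-one, cyclobutanone anti to isopropyl | O=C1[C@@H]2[C@@H](C(C)C)CC=C(C)[C@@H]2C1(Cl)Cl | intermediate
3 | cis-fused 2-methyl-5-(propan-2-yl)bicyclo[4.2.0]oct-2-en-7-one | O=C1[C@@H]2[C@@H](C(C)C)CC=C(C)[C@@H]2C1 | intermediate
4 | 5-bromofuran-2-carbonyl chloride | O=C(Cl)c1ccc(Br)o1 | starting material
5 | 8-(5-bromofuran-2-carbonyl)-2-methyl-5-(propan-2-yl)bicyclo[4.2.0]oct-2-en-7-one (enolised, C9 undefined) | O=C1[C@@H]2[C@@H](C(C)C)CC=C(C)[C@@H]2C1C(=O)c1ccc(Br)o1 | intermediate (not isolated)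
6 | methyl 2-[2-(5-bromofuran-2-yl)-2-oxoethyl]-3-methyl-6-(propan-2-yl)cyclohex-3-ene-1-carboxylate (ester and side chain cis, isopropyl trans to the ester) | COC(=O)[C@@H]1[C@@H](C(C)C)CC=C(C)[C@@H]1CC(=O)c1ccc(Br)o1 | intermediate
7 | methyl 2-[(2S)-2-(5-bromofuran-2-yl)-2-hydroxyethyl]-3-methyl-6-(propan-2-yl)cyclohex-3-ene-1-carboxylate | COC(=O)[C@@H]1[C@@H](C(C)C)CC=C(C)[C@@H]1C[C@H](O)c1ccc(Br)o1 | intermediate (not isolated)
8 | cis-fused (3S)-3-(5-bromofuran-2-yl)-5-methyl-8-(propan-2-yl)-3,4,4a,7,8,8a-hexahydro-1H-isochromen-1-one | O=C1[C@@H]2[C@@H](C(C)C)CC=C(C)[C@@H]2C[C@@H](c3ccc(Br)o3)O1 | intermediate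
9 | (3S)-3-(5-bromofuran-2-yl)-5-methyl-8-(propan-2-yl)-3,4,4a,7,8,8a-hexahydro-1H-isochromen-1-ol (anomers) | OC1[C@@H]2[C@@H](C(C)C)CC=C(C)[C@@H]2C[C@@H](c3ccc(Br)o3)O1 | intermediate
10 | (1S)-1-(5-bromofuran-2-yl)-2-[6-ethenyl-2-methyl-5-(propan-2-yl)cyclohex-2-en-1-yl]ethan-1-ol (vinyl and side chain cis, isopropyl trans to vinyl) | C=C[C@@H]1[C@@H](C(C)C)CC=C(C)[C@@H]1C[C@H](O)c1ccc(Br)o1 | intermediate
11 | methyl propiolate | C#CC(=O)OC | starting material
12 | methyl 2-(tributylstannyl)prop-2-enoate | C=C(C(=O)OC)[Sn](CCCC)(CCCC)CCCC | intermediate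
13 | methyl 2-{5-[(1S)-2-[6-ethenyl-2-methyl-5-(propan-2-yl)cyclohex-2-en-1-yl]-1-hydroxyethyl]furan-2-yl}prop-2-enoate | C=C[C@@H]1[C@@H](C(C)C)CC=C(C)[C@@H]1C[C@H](O)c1ccc(C(=C)C(=O)OC)o1 | intermediate
14 | methyl 2-{(6S)-6-[[6-ethenyl-2-methyl-5-(propan-2-yl)cyclohex-2-en-1-yl]methyl]-2-hydroxy-5-oxo-5,6-dihydro-2H-pyran-2-yl}prop-2-enoate (C4 anomers) | C=C[C@@H]1[C@@H](C(C)C)CC=C(C)[C@@H]1C[C@@H]2OC(O)(C(=C)C(=O)OC)C=CC2=O | intermediate
15 | 4,8-epoxy enone: bridged pyranone with C3 methyl ester, C2=C3, C4 hemiketal OH, O8–C4 bridge, C7 ketone, cyclohexene as in the target | COC(=O)/C1=C/[C@@H]2[C@@H](C(C)C)CC=C(C)[C@@H]2C[C@@H]3O[C@@]1(O)C=CC3=O | intermediate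
16 | pyranose diol: as 15 with C7 bearing methyl (anti to C9) and hydroxyl (syn to C9) | COC(=O)/C1=C/[C@@H]2[C@@H](C(C)C)CC=C(C)[C@@H]2C[C@@H]3O[C@@]1(O)C=C[C@]3(C)O | intermediate
17 | 1-methyl-1H-imidazole-4-carbaldehyde | Cn1cnc(C=O)c1 | starting material
18 | malonic acid | OC(=O)CC(=O)O | starting material
19 | (2E)-3-(1-methyl-1H-imidazol-4-yl)prop-2-enoic acid | OC(=O)/C=C/c1cn(C)cn1 | intermediate
20 | mixed anhydride of 19 and 2,4,6-trichlorobenzoic acid | O=C(/C=C/c1cn(C)cn1)OC(=O)c1c(Cl)cc(Cl)cc1Cl | intermediate (not isolated)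
21 | open keto diol: ten-membered 4-ketone with free 7-OH (tertiary) and 8-OH, Z C5=C6 | COC(=O)/C1=C/[C@@H]2[C@@H](C(C)C)CC=C(C)[C@@H]2C[C@H](O)[C@@](C)(O)/C=C\C1=O | intermediate (not isolated)
22 | furanose diol (8-desacyl sarcodictyin A) | COC(=O)/C1=C/[C@@H]2[C@@H](C(C)C)CC=C(C)[C@@H]2C[C@H](O)[C@]2(C)C=C[C@@]1(O)O2 | intermediate (not isolated)
23 | sarcodictyin A | COC(=O)/C1=C/[C@@H]2[C@@H](C(C)C)CC=C(C)[C@@H]2C[C@H](OC(=O)/C=C/c2cn(C)cn2)[C@]2(C)C=C[C@@]1(O)O2 | target

**Step count and risks**

Total step count: 13. Longest linear sequence: 11 steps (steps 1–6, 8–11 and 13).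

Step 10 (ring-closing metathesis). What may go wrong: the ruthenium alkylidene loaded at the C1 vinyl group fails to engage the 1,1-disubstituted acrylate next to the fully substituted C4, so that intermolecular metathesis of the vinyl groups and catalyst decay outrun ring closure. The fallback closes the macro-ring at C3–C4 by a Nozaki–Hiyama–Kishi reaction on the furan and makes the enoate afterwards by carbonylation; it sets out from 10 and comes back at 15. Silylation (t-BuMe2SiCl, imidazole, DMF) should give the silyl ether F1. Hydroboration of the vinyl group (9-BBN, THF; then NaBO3·4H2O) should give the primary alcohol F2, and Dess–Martin oxidation the aldehyde F3. CrCl2 with NiCl2 (cat.) in DMSO–THF at high dilution should close the furan-bridged carbinol F4, and Dess–Martin oxidation should give the furyl ketone F5. KN(SiMe3)2 and PhNTf2 should give the enol triflate F6 toward C2, the only enolisable side. Pd(OAc)2, PPh3, CO, MeOH and Et3N should give the methyl enoate F7, and Bu4NF the furyl carbinol F8. VO(acac)2 and t-BuOOH then oxidise the furan of F8 to the bridged pyranone 15.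

Step 13 (key step). What may go wrong: ring–chain exchange is slower than acylation of the anomeric hydroxyl, or the hindered mixed anhydride reacts too slowly, so that the pyranose is consumed without ring expansion. The fallback separates ring expansion from esterification and locks the furanose as a methyl ketal; it sets out from 16 and comes back at 23. Ac2O, DMAP and pyridine should give the ring-expanded furanose acetate F9. MeOH with PPTS should give the C4 methyl ketal F10. K2CO3 in MeOH should give the C8 alcohol F11, which can no longer return to a pyranose. Esterification with 19 (through 20, DMAP) should give the urocanate methyl ketal F12. PPTS in acetone–water then hydrolyses the ketal to 23.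

Step 11 (methyl addition). What may go wrong: the lithium lactolate opens to the enedione, so that the reagent adds to or enolises the unmasked C4 ketone, or the ester is attacked. The fallback masks C4 before the addition; it sets out from 15 and comes back at 16. MeOH with PPTS should give the methyl pyranoside F13. CeCl3/MeLi at −78 °C should give the tertiary carbinol F14, still from the face opposite the bridge. PPTS in acetone–water then frees the hemiketal to give 16.

**Further compounds**

F1 | step 10 | tert-butyldimethylsilyl ether of 10 | C=C[C@@H]1[C@@H](C(C)C)CC=C(C)[C@@H]1C[C@H](O[Si](C)(C)C(C)(C)C)c1ccc(Br)o1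
F2 | step 10 | primary alcohol from hydroboration of F1 (C3–OH) | OCC[C@@H]1[C@@H](C(C)C)CC=C(C)[C@@H]1C[C@H](O[Si](C)(C)C(C)(C)C)c1ccc(Br)o1
F3 | step 10 | C3 aldehyde | O=CC[C@@H]1[C@@H](C(C)C)CC=C(C)[C@@H]1C[C@H](O[Si](C)(C)C(C)(C)C)c1ccc(Br)o1
F4 | step 10 | furan-bridged carbinol (C3–OH, C3 undefined; furan C4 and C7 bridged by C3–C2–C1–C10–C9–C8) | OC1C[C@@H]2[C@@H](C(C)C)CC=C(C)[C@@H]2C[C@H](O[Si](C)(C)C(C)(C)C)c2ccc1o2
F5 | step 10 | furan-bridged C3 ketone | O=C1C[C@@H]2[C@@H](C(C)C)CC=C(C)[C@@H]2C[C@H](O[Si](C)(C)C(C)(C)C)c2ccc1o2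
F6 | step 10 | C2=C3 enol triflate | O=S(=O)(O/C1=C/[C@@H]2[C@@H](C(C)C)CC=C(C)[C@@H]2C[C@H](O[Si](C)(C)C(C)(C)C)c2ccc1o2)C(F)(F)F
F7 | step 10 | furan-bridged methyl enoate, O8 silyl ether | COC(=O)/C1=C/[C@@H]2[C@@H](C(C)C)CC=C(C)[C@@H]2C[C@H](O[Si](C)(C)C(C)(C)C)c2ccc1o2
F8 | step 10 | furan-bridged methyl enoate, free C8 carbinol | COC(=O)/C1=C/[C@@H]2[C@@H](C(C)C)CC=C(C)[C@@H]2C[C@H](O)c2ccc1o2
F9 | step 13 | furanose 8-acetate (8-O-acetyl analogue of 22) | COC(=O)/C1=C/[C@@H]2[C@@H](C(C)C)CC=C(C)[C@@H]2C[C@H](OC(C)=O)[C@]2(C)C=C[C@@]1(O)O2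
F10 | step 13 | C4 methyl ketal of F9 | COC(=O)/C1=C/[C@@H]2[C@@H](C(C)C)CC=C(C)[C@@H]2C[C@H](OC(C)=O)[C@]2(C)C=C[C@@]1(OC)O2
F11 | step 13 | C4 methyl ketal with free C8 hydroxyl | COC(=O)/C1=C/[C@@H]2[C@@H](C(C)C)CC=C(C)[C@@H]2C[C@H](O)[C@]2(C)C=C[C@@]1(OC)O2
F12 | step 13 | C4 methyl ketal of sarcodictyin A | COC(=O)/C1=C/[C@@H]2[C@@H](C(C)C)CC=C(C)[C@@H]2C[C@H](OC(=O)/C=C/c2cn(C)cn2)[C@]2(C)C=C[C@@]1(OC)O2
F13 | step 11 | methyl pyranoside (C4–OMe) of 15 | COC(=O)/C1=C/[C@@H]2[C@@H](C(C)C)CC=C(C)[C@@H]2C[C@@H]3O[C@@]1(OC)C=CC3=O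
F14 | step 11 | methyl pyranoside (C4–OMe) of 16 | COC(=O)/C1=C/[C@@H]2[C@@H](C(C)C)CC=C(C)[C@@H]2C[C@@H]3O[C@@]1(OC)C=C[C@]3(C)O
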